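The route rests on cutting the bond between furan C2 and C1 of the 2,5-dihydroxyphenyl ring. The key step exploits that this ring is a hydroquinone carbon-bonded to furan C2, the α-position remote from the C4 side chain, which is what remains when a furan α C–H adds in a Michael sense to p-benzoquinone and the adduct enolizes. One late operation thus joins both rings and unveils both phenols, so no phenol protection is needed. The precursor is the complete side-chain ester of a 3-substituted furan with both α C–H bonds free; its carbinol centre comes from asymmetric allylboration of furan-3-carbaldehyde, its isopropylidene terminus from cross metathesis, and its acyl centre from purchased (R)-2-methylbutanoic acid.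

Key step: step 4

Remark: (+)-B-methoxydiisopinocampheylborane, the antipode made from (−)-α-pinene, and (R)-2-methylbutanoic acid are assumed to be purchasable in high enantiomeric purity.

Step 1
Reactants: 1 furan-3-carbaldehyde; 2 allylmagnesium bromide
Product: 5 (R)-1-(furan-3-yl)but-3-en-1-ol, via B-allyldiisopinocampheylborane 3 (not isolated), via borinate ester 4 (not isolated)
Conditions: (+)-Ipc2BOMe [from (−)-α-pinene], 2, Et2O, 0 °C to rt, Mg salts filtered off; 1, Et2O, −100 °C; then 3 M NaOH, 30% H2O2, rt
Reagents that add atoms: none
Why: Brown asymmetric allylboration proceeds through a closed chair-like six-membered transition state in which the isopinocampheyl groups derived from (−)-α-pinene direct the allyl group of 3 to the Re face of the aldehyde, which sets the (R)-carbinol centre (to be confirmed by Mosher ester analysis before the material is carried on), and alkaline peroxide then cleaves borinate 4 without harming the furan.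

Step 2
Reactants: 5 (R)-1-(furan-3-yl)but-3-en-1-ol; 6 2-methyl-2-butene
Product: 7 (R)-1-(furan-3-yl)-4-methylpent-3-en-1-ol
Conditions: second-generation Grubbs catalyst RuCl2(=CHPh)(PCy3)(H2IMes) (3 mol%), 6 (large excess)/CH2Cl2, 35 °C, sealed vessel
Reagents that add atoms: none
Why: Olefin cross metathesis with a large excess of the trisubstituted alkene exchanges the terminal methylene of 5 for an isopropylidene group with loss of propene, the trisubstituted product being the least reactive alkene present and therefore the sink, while the free homoallylic hydroxyl, the furan and the carbinol centre are left alone by the ruthenium carbene.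

Step 3
Reactants: 7 (R)-1-(furan-3-yl)-4-methylpent-3-en-1-ol; 8 (R)-2-methylbutanoic acid
Product: 9 (R)-1-(furan-3-yl)-4-methylpent-3-en-1-yl (R)-2-methylbutanoate
Conditions: DCC, DMAP (10 mol%), CH2Cl2, 0 °C to rt
Reagents that add atoms: none
Why: Steglich esterification activates the acid as its O-acylisourea and acylpyridinium at 0 °C with only catalytic DMAP, conditions under which the α-centre of 8 should not epimerize through a ketene or enolate, and acylation on oxygen leaves the carbinol configuration of 7 unchanged.

Step 4
Reactants: 9 (R)-1-(furan-3-yl)-4-methylpent-3-en-1-yl (R)-2-methylbutanoate; 10 p-benzoquinone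
Product: 13 (R)-1-[5-(2,5-dihydroxyphenyl)furan-3-yl]-4-methylpent-3-en-1-yl (R)-2-methylbutanoate, via diketo adduct 11 (not isolated), via furylquinone 12 (not isolated)
Conditions: 9 added slowly to 10 (2.5 equiv), In(OTf)3 (5 mol%), MeCN, 0 °C; then aq Na2S2O4, EtOAc, rt
Reagents that add atoms: none
Why: Proposed new method: In(OTf)3 binds a quinone carbonyl oxygen, furan C5 of 9 attacks the neighbouring quinone CH carbon in a Michael sense to give an oxygen-stabilized σ-complex, proton loss restores the furan to give diketo adduct 11, and enolization of 11, driven by the gain of benzenoid aromaticity, delivers the hydroquinone. The closest known reaction type is the acid- or Lewis-acid-catalysed Friedel-Crafts conjugate addition of 2-alkylfurans and indoles to p-benzoquinone, and the untested element is a 3-substituted furan without an α-donor reacting at C5 next to an ionizable furylcarbinyl ester. No ring is closed and no stereocentre is created, and the base-free conditions with a low loading of a mild Lewis acid at 0 °C in a coordinating solvent are chosen so that neither existing centre is touched. The step needs C5 over C2 selectivity, which the substrate secures through the branched, inductively electron-poor acyloxy-bearing methine on C3: it screens C2 and offers no stabilization to the σ-complex of C2 attack, whose charge sits on C3, whereas C5 attack spreads the charge over C4, C2 and the ring oxygen. It also needs mono-addition, which is secured by adding 9 slowly to surplus 10, so that the first-formed hydroquinone is converted by redox exchange into furylquinone 12, whose electron-poor substituent deactivates the remaining furan α-position while free 10 outcompetes 12 for the furan. Aqueous Na2S2O4 then reduces 12 and the surplus 10, so that all coupled material is collected as the target hydroquinone 13 and the hydroquinone from 10 is washed out.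

Compound list
1 | furan-3-carbaldehyde | O=Cc1ccoc1 | starting material
2 | allylmagnesium bromide | C=CC[Mg]Br | starting material
3 | B-allyldiisopinocampheylborane, both isopinocampheyl groups from (−)-α-pinene (not isolated) | C=CCB([C@H]1C[C@H]2C[C@@H]([C@@H]1C)C2(C)C)[C@H]1C[C@H]2C[C@@H]([C@@H]1C)C2(C)C | intermediate
4 | (R)-1-(furan-3-yl)but-3-en-1-yl diisopinocampheylborinate (not isolated) | C=CC[C@@H](OB([C@H]1C[C@H]2C[C@@H]([C@@H]1C)C2(C)C)[C@H]1C[C@H]2C[C@@H]([C@@H]1C)C2(C)C)c1ccoc1 | intermediate
5 | (R)-1-(furan-3-yl)but-3-en-1-ol | O[C@H](CC=C)c1ccoc1 | intermediate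
6 | 2-methyl-2-butene | CC=C(C)C | starting material
7 | (R)-1-(furan-3-yl)-4-methylpent-3-en-1-ol | O[C@H](CC=C(C)C)c1ccoc1 | intermediate
8 | (R)-2-methylbutanoic acid | CC[C@@H](C)C(=O)O | starting material
9 | (R)-1-(furan-3-yl)-4-methylpent-3-en-1-yl (R)-2-methylbutanoate | CC[C@@H](C)C(=O)O[C@H](CC=C(C)C)c1ccoc1 | intermediate
10 | p-benzoquinone | O=C1C=CC(=O)C=C1 | starting material
11 | (R)-1-[5-(2,5-dioxocyclohex-3-en-1-yl)furan-3-yl]-4-methylpent-3-en-1-yl (R)-2-methylbutanoate, diketo adduct, ring CH centre undefined (not isolated) | CC[C@@H](C)C(=O)O[C@H](CC=C(C)C)c1coc(C2CC(=O)C=CC2=O)c1 | intermediate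
12 | (R)-1-[5-(3,6-dioxocyclohexa-1,4-dien-1-yl)furan-3-yl]-4-methylpent-3-en-1-yl (R)-2-methylbutanoate, furylquinone (not isolated) | CC[C@@H](C)C(=O)O[C@H](CC=C(C)C)c1coc(C2=CC(=O)C=CC2=O)c1 | intermediate
13 | (R)-1-[5-(2,5-dihydroxyphenyl)furan-3-yl]-4-methylpent-3-en-1-yl (R)-2-methylbutanoate (CNP0144658.1) | CC[C@@H](C)C(=O)O[C@H](CC=C(C)C)c1coc(-c2cc(O)ccc2O)c1 | target

Total steps: 4. Longest linear sequence: 4 steps, from 1 to 13.

Steps most likely to fail

1. Step 4. What may go wrong: attack at furan C2 instead of C5, ionization of the furylcarbinyl ester by the Lewis acid with erosion of the carbinol centre, capture of the activated quinone by the trisubstituted alkene, or a second addition to the quinone or to the furan. The fallback uses known chemistry, sets out from 9 and comes back at 13. Sterically governed C–H borylation of the unhindered furan C5–H ([Ir(OMe)(cod)]2, 4,4'-di-tert-butyl-2,2'-bipyridine, B2pin2, hexane, rt) should give the furan-5-yl pinacol boronate F1. Separately, commercial bromohydroquinone would be silylated (TBSCl, imidazole, DMF) to 2-bromo-1,4-bis(tert-butyldimethylsilyloxy)benzene F2. Suzuki–Miyaura coupling of F1 with F2 (Pd(dppf)Cl2, K3PO4, THF/H2O, 45 °C) should give the bis(tert-butyldimethylsilyl) ether of the target F3. Buffered fluoride (TBAF, AcOH, THF, 0 °C) should then free both phenols without touching the ester and give 13.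

2. Step 2. What may go wrong: transfer of the ethylidene instead of the isopropylidene end of the trisubstituted alkene, stalling before full conversion, or alkene migration by ruthenium hydride species. The fallback sets out from 5 and comes back at 7. Silylation (TBSCl, imidazole, DMF) should give the silyl ether F4. Oxidative cleavage of its terminal alkene (OsO4 cat., NaIO4, 2,6-lutidine, dioxane/H2O) should give the β-silyloxy aldehyde F5. Wittig olefination with isopropylidenetriphenylphosphorane (from isopropyltriphenylphosphonium iodide and n-BuLi, THF, −78 to 0 °C) should give the silyl ether of the prenyl carbinol F6. Desilylation (TBAF, THF, 0 °C) should return 7.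

3. Step 1. What may go wrong: insufficient facial selectivity in the allyl transfer, or delivery to the opposite face if the antipode assignment does not hold. The fallback sets out from 1 and 2 and comes back at 5. Direct addition of 2 to 1 (THF, −78 °C) should give the racemic carbinol F7. Lipase-catalysed acylation (Amano lipase PS, vinyl acetate, MTBE, rt) is expected, by the empirical size rule for secondary aryl carbinols, to acylate the (R)-enantiomer and give the (R)-acetate F8, which is separated from the unreacted (S)-alcohol. Methanolysis (K2CO3, MeOH, rt) should then give 5, with the configuration checked by the same Mosher analysis.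

Further compounds
F1 | step 4 | (R)-4-methyl-1-[5-(4,4,5,5-tetramethyl-1,3,2-dioxaborolan-2-yl)furan-3-yl]pent-3-en-1-yl (R)-2-methylbutanoate | CC[C@@H](C)C(=O)O[C@H](CC=C(C)C)c1coc(B2OC(C)(C)C(C)(C)O2)c1
F2 | step 4 | 2-bromo-1,4-bis(tert-butyldimethylsilyloxy)benzene | CC(C)(C)[Si](C)(C)Oc1ccc(O[Si](C)(C)C(C)(C)C)c(Br)c1
F3 | step 4 | (R)-1-{5-[2,5-bis(tert-butyldimethylsilyloxy)phenyl]furan-3-yl}-4-methylpent-3-en-1-yl (R)-2-methylbutanoate | CC[C@@H](C)C(=O)O[C@H](CC=C(C)C)c1coc(-c2cc(O[Si](C)(C)C(C)(C)C)ccc2O[Si](C)(C)C(C)(C)C)c1
F4 | step 2 | (R)-tert-butyl{[1-(furan-3-yl)but-3-en-1-yl]oxy}dimethylsilane | C=CC[C@@H](O[Si](C)(C)C(C)(C)C)c1ccoc1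
F5 | step 2 | (R)-3-(tert-butyldimethylsilyloxy)-3-(furan-3-yl)propanal | O=CC[C@@H](O[Si](C)(C)C(C)(C)C)c1ccoc1
F6 | step 2 | (R)-tert-butyl{[1-(furan-3-yl)-4-methylpent-3-en-1-yl]oxy}dimethylsilane | CC(C)=CC[C@@H](O[Si](C)(C)C(C)(C)C)c1ccoc1
F7 | step 1 | rac-1-(furan-3-yl)but-3-en-1-ol | OC(CC=C)c1ccoc1
F8 | step 1 | (R)-1-(furan-3-yl)but-3-en-1-yl acetate | CC(=O)O[C@H](CC=C)c1ccoc1
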